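**Plan**

Numbering: ring A is the benzoate ring (ester on C1', hydroxyls on C2'/C4', ether oxygen on C6'); ring B is the aryloxy ring (ether oxygen on C1, OH on C2, prenyl on C3/C4, OMe on C5/C6).
Retrosynthesis: the ester C(=O)–OMe bond is cut first, folding the C1' carbonyl of ring A onto the C2 oxygen of ring B as a seven-membered dibenzo-1,4-dioxepinone lactone. The lactone C2–O bond is then cut back to C2–H, which is possible because C2 is the one ring B carbon that can be carried through unsubstituted.
Further cuts: the diaryl ether C6'–O bond (ring B phenol plus ring A aryl triflate), the C1–O bond of the ring B phenol (directed lithiation), and the two ArCH2–CH= bonds of the prenyl groups (benzylic dibromide from meconin plus an alkenyl Grignard reagent).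
Forward: ring B is built up (steps 1–4), ring A is protected and activated (steps 5–6), the ether is joined (step 7) and the acid freed (step 8). The only new ring, the seven-membered lactone, is closed by anodic C–H/O–H coupling (step 9), reopened by methoxide (step 10), and the MOM ethers are removed (step 11).
Stereochemistry: none to set; the target has no stereocentre and both alkenes end in two methyl groups.

Key step: step 9

Remark: meconin is taken as a purchasable phthalide, and MOM ethers are chosen for ring A because they should survive hydroxide, methoxide and buffered anodic conditions and leave under mild acid.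

**Route**

Step 1
Reactants: 1 meconin (6,7-dimethoxy-3H-2-benzofuran-1-one)
Product: 2 [2-(hydroxymethyl)-3,4-dimethoxyphenyl]methanol
Conditions: LiAlH4, THF, 0 °C to rt; aq. NaOH work-up
Reagents that add atoms: none
Why: Hydride reduction of the lactone (LiAlH4 reduction of an ester) should open meconin to the 1,2-benzenedimethanol, the aryl methyl ethers being inert to hydride.

Step 2
Reactants: 2 [2-(hydroxymethyl)-3,4-dimethoxyphenyl]methanol
Product: 3 1,2-bis(bromomethyl)-3,4-dimethoxybenzene
Conditions: PBr3, CH2Cl2, 0 °C to rt; used without storage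
Reagents that add atoms: phosphorus tribromide BrP(Br)Br
Why: Substitution of both benzylic alcohols by bromide through their phosphite esters (SN2 with PBr3) should be fast on this electron-rich benzylic system, and the cold aprotic medium disfavours acid-catalysed closure to the cyclic ether.

Step 3
Reactants: 3 1,2-bis(bromomethyl)-3,4-dimethoxybenzene; 4 2-methylprop-1-enylmagnesium bromide
Product: 5 1,2-dimethoxy-3,4-bis(3-methylbut-2-enyl)benzene
Conditions: 4 (3 equiv), CuI (10 mol %), THF, −30 to 0 °C
Reagents that add atoms: 2-methylprop-1-enylmagnesium bromide CC(C)=C[Mg]Br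
Why: Copper-catalysed cross-coupling of an alkenyl Grignard reagent with benzylic bromides (organocuprate displacement, monovalent copper as carrier) should form both C(sp3)–C(sp2) bonds and so create the two prenyl groups, a standard way from benzyl halides to allyl- and prenylarenes.

Step 4
Reactants: 5 1,2-dimethoxy-3,4-bis(3-methylbut-2-enyl)benzene
Product: 8 2,3-dimethoxy-4,5-bis(3-methylbut-2-enyl)phenol, via aryllithium 6 (not isolated), via dimethyl arylboronate 7 (not isolated)
Conditions: n-BuLi, TMEDA, Et2O, 0 °C; B(OMe)3, −78 °C to rt; 30 % H2O2, aq. NaOH, 0 °C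
Reagents that add atoms: n-butyllithium [Li]CCCC (the lithium of 6), trimethyl borate COB(OC)OC (the boron and its methoxy groups in 7), hydrogen peroxide OO (the phenol oxygen of 8)
Why: Directed ortho-metalation: in ether with TMEDA the butyllithium complexed to the outer methoxy group should remove the adjacent ring hydrogen (the only C–H next to an oxygen) faster than a prenyl CH2 hydrogen, and borate trapping followed by the peroxide-induced 1,2-shift of aryl from boron to oxygen turns the C–Li bond into the phenol.

Step 5
Reactants: 9 methyl 2,4,6-trihydroxybenzoate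
Product: 10 methyl 2-hydroxy-4,6-bis(methoxymethoxy)benzoate
Conditions: MOMCl (2.2 equiv), i-Pr2NEt, CH2Cl2, 0 °C to rt
Reagents that add atoms: chloromethyl methyl ether COCCl
Why: Williamson-type O-alkylation with an α-chloro ether should protect the para hydroxyl and one of the two equivalent ortho hydroxyls, while the last ortho hydroxyl, held in a hydrogen bond to the ester carbonyl, stays free, as is usual for 2,4,6-trihydroxyaryl carbonyl compounds.

Step 6
Reactants: 10 methyl 2-hydroxy-4,6-bis(methoxymethoxy)benzoate
Product: 11 methyl 2,4-bis(methoxymethoxy)-6-(trifluoromethylsulfonyloxy)benzoate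
Conditions: PhNTf2, K2CO3, DMF, rt
Reagents that add atoms: N-phenylbis(trifluoromethanesulfonimide) O=S(=O)(N(c1ccccc1)S(=O)(=O)C(F)(F)F)C(F)(F)F
Why: O-Sulfonylation of the chelated phenoxide with the mild triflyl donor PhNTf2 should give the aryl triflate without touching the MOM acetals or the ester.

Step 7
Reactants: 8 2,3-dimethoxy-4,5-bis(3-methylbut-2-enyl)phenol; 11 methyl 2,4-bis(methoxymethoxy)-6-(trifluoromethylsulfonyloxy)benzoate
Product: 12 methyl 2-[2,3-dimethoxy-4,5-bis(3-methylbut-2-enyl)phenoxy]-4,6-bis(methoxymethoxy)benzoate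
Conditions: Pd2(dba)3 (2.5 mol %), 2-di-tert-butylphosphino-2',4',6'-triisopropylbiphenyl, K3PO4, toluene, 100 °C
Reagents that add atoms: none
Why: Palladium-catalysed C–O cross-coupling of a phenol with an aryl triflate (Buchwald–Hartwig etherification): zerovalent palladium should insert into the C–OTf bond, which is activated by the ortho ester and not deactivated by the two meta alkoxy groups, and the bulky di-tert-butylbiarylphosphine drives C–O reductive elimination, each partner having only one substituent ortho to the reacting centre.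

Step 8
Reactants: 12 methyl 2-[2,3-dimethoxy-4,5-bis(3-methylbut-2-enyl)phenoxy]-4,6-bis(methoxymethoxy)benzoate
Product: 13 2-[2,3-dimethoxy-4,5-bis(3-methylbut-2-enyl)phenoxy]-4,6-bis(methoxymethoxy)benzoic acid
Conditions: KOH, DMSO/H2O (4:1), 80 °C; then cold 1 M HCl to pH 4
Reagents that add atoms: potassium hydroxide [K+].[OH-]
Why: Saponification of the methyl ester, which needs the hydroxide/DMSO medium because two ortho oxygen substituents shield the carbonyl, should leave MOM acetals, aryl ethers and alkenes untouched, and brief cold acidification frees the acid without acetal loss.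

Step 9
Reactants: 13 2-[2,3-dimethoxy-4,5-bis(3-methylbut-2-enyl)phenoxy]-4,6-bis(methoxymethoxy)benzoic acid
Product: 14 6,7-dimethoxy-1,3-bis(methoxymethoxy)-8,9-bis(3-methylbut-2-enyl)-11H-dibenzo[b,e][1,4]dioxepin-11-one
Conditions: undivided cell, graphite anode, Pt cathode, constant current (ca. 2 mA cm−2, stopped at 2.2 F mol−1), n-Bu4NPF6 (0.1 M), 2,6-lutidine (2 equiv), (CF3)2CHOH/CH2Cl2 (1:4), rt
Reagents that add atoms: none
Why: Proposed new method: ring B, with three oxygen and two alkyl donors, is the most easily oxidised part of 13, so the anode should remove one electron from it to give an arene radical cation; the carboxyl group on C1' of ring A, hydrogen-bonded to lutidine, then adds through oxygen to C2, and a second electron transfer with loss of the C2 proton restores the arene while protons are reduced to H2 at the cathode. The closest known reaction type is the anodic, or trivalent-iodine-mediated, dehydrogenative lactonisation of biaryl-2-carboxylic acids to six-membered benzocoumarins; it has not been shown for 2-aryloxybenzoic acids, where oxygen-centred aroyloxy radicals are known instead to trigger a 1,5-aryl shift from oxygen to oxygen. The one ring formed, the seven-membered 1,4-dioxepinone, closes by 7-endo-trig attack of the carboxyl oxygen on C2 (the C1–C2 bond of ring B lies inside the new ring), the bent diaryl ether and the twisted carboxyl group placing that oxygen over the C1–C2 edge of ring B. No stereocentre is created. The step needs selectivity for ring B over ring A and the alkenes, for C2 over ipso attack at C1 (the 6-exo mode that would end in aryl migration) and for nuclear over benzylic oxidation: ring A is deactivated by its carboxyl group and trisubstituted alkenes are expected to oxidise at clearly higher potential, C2 is the only unsubstituted carbon of ring B and sits ortho to the ether oxygen and para to the C5 methoxy group where the radical cation carries charge, and the fluorinated alcohol with a weak hindered base stabilises the radical cation, keeps free carboxylate and hence aroyloxy radicals scarce, and takes the C2 proton of the σ-complex irreversibly while being too weak to strip a prenyl CH2 proton quickly.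

Step 10
Reactants: 14 6,7-dimethoxy-1,3-bis(methoxymethoxy)-8,9-bis(3-methylbut-2-enyl)-11H-dibenzo[b,e][1,4]dioxepin-11-one
Product: 15 methyl 2-[2-hydroxy-5,6-dimethoxy-3,4-bis(3-methylbut-2-enyl)phenoxy]-4,6-bis(methoxymethoxy)benzoate
Conditions: NaOMe (1.5 equiv), MeOH/THF, 0 °C; AcOH quench
Reagents that add atoms: sodium methoxide [Na+].[O-]C
Why: Transesterification (methanolysis of an aryl ester): methoxide should add to the lactone carbonyl and expel the ring B C2 phenoxide, a far better leaving group than methoxide, which opens the seven-membered ring to the methyl ester and the free C2 hydroxyl, the low temperature guarding against Smiles migration of ring A between the two adjacent ring B oxygens.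

Step 11
Reactants: 15 methyl 2-[2-hydroxy-5,6-dimethoxy-3,4-bis(3-methylbut-2-enyl)phenoxy]-4,6-bis(methoxymethoxy)benzoate
Product: 16 methyl 2,4-dihydroxy-6-[2-hydroxy-5,6-dimethoxy-3,4-bis(3-methylbut-2-enyl)phenoxy]benzoate (4-methylhydroatrovirinone)
Conditions: 3 M aq. HCl, MeOH, rt to 40 °C
Reagents that add atoms: none
Why: Acid-catalysed acetal cleavage (MOM removal by transacetalisation to dimethoxymethane) should free both ring A phenols under conditions routinely mild enough to spare ortho-prenylphenols from cyclising to chromans, the methyl ester and methyl ethers being inert.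

**Compound list**

1 | meconin (6,7-dimethoxy-3H-2-benzofuran-1-one) | COc1ccc2COC(=O)c2c1OC | starting material
2 | [2-(hydroxymethyl)-3,4-dimethoxyphenyl]methanol | COc1ccc(CO)c(CO)c1OC | intermediate
3 | 1,2-bis(bromomethyl)-3,4-dimethoxybenzene | COc1ccc(CBr)c(CBr)c1OC | intermediate
4 | 2-methylprop-1-enylmagnesium bromide | CC(C)=C[Mg]Br | starting material
5 | 1,2-dimethoxy-3,4-bis(3-methylbut-2-enyl)benzene | COc1ccc(CC=C(C)C)c(CC=C(C)C)c1OC | intermediate
6 | [2,3-dimethoxy-4,5-bis(3-methylbut-2-enyl)phenyl]lithium | [Li]c1cc(CC=C(C)C)c(CC=C(C)C)c(OC)c1OC | intermediate (not isolated)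
7 | dimethyl [2,3-dimethoxy-4,5-bis(3-methylbut-2-enyl)phenyl]boronate | COB(OC)c1cc(CC=C(C)C)c(CC=C(C)C)c(OC)c1OC | intermediate (not isolated)
8 | 2,3-dimethoxy-4,5-bis(3-methylbut-2-enyl)phenol | Oc1cc(CC=C(C)C)c(CC=C(C)C)c(OC)c1OC | intermediate
9 | methyl 2,4,6-trihydroxybenzoate | COC(=O)c1c(O)cc(O)cc1O | starting material
10 | methyl 2-hydroxy-4,6-bis(methoxymethoxy)benzoate | COC(=O)c1c(O)cc(OCOC)cc1OCOC | intermediate
11 | methyl 2,4-bis(methoxymethoxy)-6-(trifluoromethylsulfonyloxy)benzoate | COC(=O)c1c(OCOC)cc(OCOC)cc1OS(=O)(=O)C(F)(F)F | intermediate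
12 | methyl 2-[2,3-dimethoxy-4,5-bis(3-methylbut-2-enyl)phenoxy]-4,6-bis(methoxymethoxy)benzoate | COC(=O)c1c(OCOC)cc(OCOC)cc1Oc1cc(CC=C(C)C)c(CC=C(C)C)c(OC)c1OC | intermediate
13 | 2-[2,3-dimethoxy-4,5-bis(3-methylbut-2-enyl)phenoxy]-4,6-bis(methoxymethoxy)benzoic acid | OC(=O)c1c(OCOC)cc(OCOC)cc1Oc1cc(CC=C(C)C)c(CC=C(C)C)c(OC)c1OC | intermediate
14 | 6,7-dimethoxy-1,3-bis(methoxymethoxy)-8,9-bis(3-methylbut-2-enyl)-11H-dibenzo[b,e][1,4]dioxepin-11-one | O=C1Oc2c(CC=C(C)C)c(CC=C(C)C)c(OC)c(OC)c2Oc2cc(OCOC)cc(OCOC)c12 | intermediate
15 | methyl 2-[2-hydroxy-5,6-dimethoxy-3,4-bis(3-methylbut-2-enyl)phenoxy]-4,6-bis(methoxymethoxy)benzoate | COC(=O)c1c(OCOC)cc(OCOC)cc1Oc1c(O)c(CC=C(C)C)c(CC=C(C)C)c(OC)c1OC | intermediate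
16 | methyl 2,4-dihydroxy-6-[2-hydroxy-5,6-dimethoxy-3,4-bis(3-methylbut-2-enyl)phenoxy]benzoate (4-methylhydroatrovirinone) | COC(=O)c1c(O)cc(O)cc1Oc1c(O)c(CC=C(C)C)c(CC=C(C)C)c(OC)c1OC | target

**Step count and risks**

Total step count: 11. Longest linear sequence: 9 steps (steps 1–4 and 7–11, from meconin); the ring A branch (steps 5–6) joins at step 7.

Steps most likely to fail:

1. Step 9 (proposed new method). What may go wrong:
- capture of the radical cation at the ipso carbon C1, followed by migration of ring B from the ether oxygen to the carboxyl oxygen;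
- proton loss from a prenyl CH2 group of the radical cation, followed by benzylic oxidation;
- acetal loss in the acidic layer at the anode.

Fallback, known reactions only: the C2 oxygen is brought in by a second directed metalation before the ether is made, so no lactone is needed. It sets out from phenol 8 and returns to the route at 16. Phenol 8 is carbamoylated (ClCONEt2, NaH, THF) to 2,3-dimethoxy-4,5-bis(3-methylbut-2-enyl)phenyl N,N-diethylcarbamate F1. The carbamate, a much stronger director than methoxy, guides s-BuLi/TMEDA (THF, −78 °C) to its only free ortho position and gives {2-[(diethylcarbamoyl)oxy]-3,4-dimethoxy-5,6-bis(3-methylbut-2-enyl)phenyl}lithium F2. This is trapped with B(OMe)3 as dimethyl {2-[(diethylcarbamoyl)oxy]-3,4-dimethoxy-5,6-bis(3-methylbut-2-enyl)phenyl}boronate F3 and oxidised (NaBO3·4H2O, THF/H2O) to 2-hydroxy-5,6-dimethoxy-3,4-bis(3-methylbut-2-enyl)phenyl N,N-diethylcarbamate F4. The new phenol is protected (MOMCl, i-Pr2NEt, CH2Cl2) as 5,6-dimethoxy-2-(methoxymethoxy)-3,4-bis(3-methylbut-2-enyl)phenyl N,N-diethylcarbamate F5. LiAlH4 in THF then removes the carbamate to give 2,3-dimethoxy-6-(methoxymethoxy)-4,5-bis(3-methylbut-2-enyl)phenol F6. Coupling of F6 with triflate 11 under the conditions of step 7 gives methyl 2-[2,3-dimethoxy-6-(methoxymethoxy)-4,5-bis(3-methylbut-2-enyl)phenoxy]-4,6-bis(methoxymethoxy)benzoate F7. HCl in methanol, as in step 11, removes all three MOM ethers and gives 16.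

2. Step 4. What may go wrong: removal of a doubly activated benzylic/allylic proton of a prenyl group instead of the ring hydrogen, leading to side-chain functionalisation or alkene isomerisation.

Fallback, without any carbanion: it sets out from 5 and returns at 8. Iridium-catalysed, sterically governed C–H borylation ([Ir(OMe)(cod)]2, a complex of monovalent iridium, with 4,4'-di-tert-butyl-2,2'-bipyridine and B2pin2, THF, 80 °C) should place boron at the ring C–H beside the methoxy group, the less hindered of the two ring hydrogens. This gives 2-[2,3-dimethoxy-4,5-bis(3-methylbut-2-enyl)phenyl]-4,4,5,5-tetramethyl-1,3,2-dioxaborolane F8, which NaBO3·4H2O in THF/H2O oxidises to 8.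

3. Step 7. What may go wrong: attack of the phenoxide at sulfur of the triflate (S–O cleavage back to the ring A phenol) or slow C–O reductive elimination from palladium.

Fallback, with the polarity of ring A reversed: it sets out from 11 and returns at 12. Miyaura borylation of 11 (B2pin2, PdCl2(dppf), KOAc, dioxane, 80 °C) gives methyl 2,4-bis(methoxymethoxy)-6-(4,4,5,5-tetramethyl-1,3,2-dioxaborolan-2-yl)benzoate F9. Chan–Lam coupling of F9 with phenol 8 (Cu(OAc)2, a salt of divalent copper, pyridine, 4 Å molecular sieves, air, CH2Cl2, rt) then forms the diaryl ether 12.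

**Further compounds**

F1 | step 9 | 2,3-dimethoxy-4,5-bis(3-methylbut-2-enyl)phenyl N,N-diethylcarbamate | CCN(CC)C(=O)Oc1cc(CC=C(C)C)c(CC=C(C)C)c(OC)c1OC
F2 | step 9 | {2-[(diethylcarbamoyl)oxy]-3,4-dimethoxy-5,6-bis(3-methylbut-2-enyl)phenyl}lithium | CCN(CC)C(=O)Oc1c([Li])c(CC=C(C)C)c(CC=C(C)C)c(OC)c1OC
F3 | step 9 | dimethyl {2-[(diethylcarbamoyl)oxy]-3,4-dimethoxy-5,6-bis(3-methylbut-2-enyl)phenyl}boronate | CCN(CC)C(=O)Oc1c(B(OC)OC)c(CC=C(C)C)c(CC=C(C)C)c(OC)c1OC
F4 | step 9 | 2-hydroxy-5,6-dimethoxy-3,4-bis(3-methylbut-2-enyl)phenyl N,N-diethylcarbamate | CCN(CC)C(=O)Oc1c(O)c(CC=C(C)C)c(CC=C(C)C)c(OC)c1OC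
F5 | step 9 | 5,6-dimethoxy-2-(methoxymethoxy)-3,4-bis(3-methylbut-2-enyl)phenyl N,N-diethylcarbamate | CCN(CC)C(=O)Oc1c(OCOC)c(CC=C(C)C)c(CC=C(C)C)c(OC)c1OC
F6 | step 9 | 2,3-dimethoxy-6-(methoxymethoxy)-4,5-bis(3-methylbut-2-enyl)phenol | Oc1c(OCOC)c(CC=C(C)C)c(CC=C(C)C)c(OC)c1OC
F7 | step 9 | methyl 2-[2,3-dimethoxy-6-(methoxymethoxy)-4,5-bis(3-methylbut-2-enyl)phenoxy]-4,6-bis(methoxymethoxy)benzoate | COC(=O)c1c(OCOC)cc(OCOC)cc1Oc1c(OCOC)c(CC=C(C)C)c(CC=C(C)C)c(OC)c1OC
F8 | step 4 | 2-[2,3-dimethoxy-4,5-bis(3-methylbut-2-enyl)phenyl]-4,4,5,5-tetramethyl-1,3,2-dioxaborolane | CC1(C)OB(OC1(C)C)c1cc(CC=C(C)C)c(CC=C(C)C)c(OC)c1OC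
F9 | step 7 | methyl 2,4-bis(methoxymethoxy)-6-(4,4,5,5-tetramethyl-1,3,2-dioxaborolan-2-yl)benzoate | COC(=O)c1c(OCOC)cc(OCOC)cc1B1OC(C)(C)C(C)(C)O1
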